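**Plan**
- Retrosynthesis: the four O–CH3 bonds are cut first; then, in one ring of the tetramethyl ether, the C1–CH2 bond and the adjacent C2–Br bond are cut together.
- Enabling feature: in each ring C1 (carrying the CH2) and C2 (Br) are neighbours, and C2 is flanked on its other side by the C3 bromine. A C1≡C2 aryne polarised by that bromine can therefore take carbon at C1 and then bromine at C2.
- The aryne comes from a 3-bromo-2-iodoaryl triflate (three steps from 3-bromo-4,5-dimethoxybenzaldehyde). The nucleophile is the 2,3-dibromo-4,5-dimethoxybenzyl Grignard reagent (five steps from 5-bromovanillin).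
- Forward: no ring is built; the two preformed benzene rings are joined through the CH2 group in step 9 and the catechols are unmasked in step 10.
- The target has no stereocentre, so no stereochemistry has to be set.

Key step: step 9

Remark on the chemistry: ring atoms keep the target numbering throughout (C1 CH2, C2 and C3 Br, C4 and C5 O, C6 H). It is assumed that a 2-magnesioaryl triflate loses triflate well below the temperature at which an ortho-bromoaryl-magnesium loses MgBrCl.

**Route**

Step 1
Reactants: 1 3-bromo-4,5-dimethoxybenzaldehyde
Product: 3 3-bromo-4,5-dimethoxyphenol, via 3-bromo-4,5-dimethoxyphenyl formate 2 (not isolated)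
Conditions: mCPBA (1.3 equiv), CH2Cl2, 0 °C → rt; then MeOH, HCl (cat.), rt
Reagents that add atoms: meta-chloroperoxybenzoic acid (mCPBA), OOC(=O)c1cccc(Cl)c1
Why: Baeyer–Villiger oxidation, in which the alkoxy-rich aryl group migrates in the Criegee adduct to give the aryl formate, which acid-catalysed methanolysis should cleave to the phenol as is routine for alkoxybenzaldehydes.

Step 2
Reactants: 3 3-bromo-4,5-dimethoxyphenol
Product: 4 3-bromo-2-iodo-4,5-dimethoxyphenol
Conditions: NIS (1.0 equiv), MeCN, −20 → 0 °C, dark
Reagents that add atoms: N-iodosuccinimide (NIS), O=C1CCC(=O)N1I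
Why: Electrophilic aromatic iodination of an electron-rich phenol should occur at C2, which is ortho to the hydroxyl and para to the in-plane C5 methoxy group, while C6 is shielded by the methyl of that methoxy group, the same preference that places the second bromine next to the first in step 4.

Step 3
Reactants: 4 3-bromo-2-iodo-4,5-dimethoxyphenol
Product: 5 3-bromo-2-iodo-4,5-dimethoxyphenyl trifluoromethanesulfonate
Conditions: Tf2O, pyridine, CH2Cl2, 0 °C
Reagents that add atoms: trifluoromethanesulfonic anhydride (Tf2O), FC(F)(F)S(=O)(=O)OS(=O)(=O)C(F)(F)F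
Why: Standard O-sulfonylation of a phenol, with triflate chosen as leaving group because a 2-magnesioaryl triflate should form the aryne already at −78 °C.

Step 4
Reactants: 6 5-bromovanillin (3-bromo-4-hydroxy-5-methoxybenzaldehyde)
Product: 7 2,3-dibromo-4-hydroxy-5-methoxybenzaldehyde
Conditions: Br2 (1.2 equiv), Fe powder (cat.), AcOH, rt → 60 °C
Reagents that add atoms: bromine, BrBr
Why: Electrophilic aromatic bromination, with FeBr3 formed in the flask, goes para to the methoxy group once the position ortho to the hydroxyl is occupied, a well-established way to the 5,6-dibromovanillin pattern.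

Step 5
Reactants: 7 2,3-dibromo-4-hydroxy-5-methoxybenzaldehyde
Product: 8 2,3-dibromo-4,5-dimethoxybenzaldehyde
Conditions: MeI, K2CO3, DMF, rt
Reagents that add atoms: iodomethane, CI
Why: Williamson O-methylation of an acidic, halogen-flanked phenoxide is reliable.

Step 6
Reactants: 8 2,3-dibromo-4,5-dimethoxybenzaldehyde
Product: 9 (2,3-dibromo-4,5-dimethoxyphenyl)methanol
Conditions: NaBH4, MeOH/THF, 0 °C
Reagents that add atoms: none
Why: Hydride reduction of an aryl aldehyde to the benzyl alcohol leaves the aryl bromides and methyl ethers untouched.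

Step 7
Reactants: 9 (2,3-dibromo-4,5-dimethoxyphenyl)methanol
Product: 10 2,3-dibromo-4,5-dimethoxybenzyl chloride
Conditions: SOCl2, DMF (cat.), CH2Cl2, 0 °C → rt
Reagents that add atoms: thionyl chloride, ClS(Cl)=O
Why: Chlorodehydroxylation of a benzylic alcohol through its chlorosulfite gives the chloride, preferred over the bromide because it is less prone to Wurtz coupling in the next step.

Step 8
Reactants: 10 2,3-dibromo-4,5-dimethoxybenzyl chloride
Product: 11 (2,3-dibromo-4,5-dimethoxybenzyl)magnesium chloride (titrated solution, used at once)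
Conditions: Mg turnings (3 equiv), 2-MeTHF, 0 °C, slow addition, high dilution
Reagents that add atoms: magnesium, [Mg]
Why: Grignard formation by insertion of magnesium into the benzylic C–Cl bond is faster than insertion into electron-rich aryl C–Br bonds, as in the routine preparation of ortho-bromobenzyl Grignard reagents, and cold dilute 2-MeTHF limits Wurtz coupling.

Step 9
Reactants: 5 3-bromo-2-iodo-4,5-dimethoxyphenyl trifluoromethanesulfonate; 11 (2,3-dibromo-4,5-dimethoxybenzyl)magnesium chloride
Product: 15 bis(2,3-dibromo-4,5-dimethoxyphenyl)methane, via 2-magnesiated aryl triflate 12 (not isolated), via 3-bromo-4,5-dimethoxybenzyne 13 (not isolated), via benzylated 2-bromoaryl-magnesium chloride 14 (not isolated)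
Conditions: 5 (1.0 equiv) and 11 (1.5 equiv), THF/2-MeTHF, −78 °C; Me3SiCH2MgCl (1.1 equiv) dropwise, −78 °C, 1 h; then BrCl2C–CCl2Br (3 equiv) in THF, −78 → −20 °C; aq NH4Cl
Reagents that add atoms: 1,2-dibromo-1,1,2,2-tetrachloroethane, ClC(Cl)(Br)C(Cl)(Cl)Br
Why: Iodine–magnesium exchange of the C2 iodide of 5 with Me3SiCH2MgCl gives 12, which loses triflate from C1 already at −78 °C to form the C1≡C2 aryne 13; the benzylic carbon of 11 adds to C1 to give aryl-magnesium 14, and halophilic attack of 14 on BrCl2C–CCl2Br forms the C2–Br bond. The closest known reaction type is the carbomagnesiation of arynes generated from 2-iodoaryl sulfonates or triflates by halogen–magnesium exchange, followed by electrophilic trapping of the new aryl-magnesium. No ring is closed and no stereocentre is formed. Regioselectivity is required and is secured by the C3 bromine, whose inductive pull distorts the aryne so that the nucleophile attacks the remote, unhindered C1 and the carbanion develops at C2 beside bromine. Chemoselectivity is required as well: exchange at −78 °C touches only the C–I bond and none of the aryl bromides, the silylmethyl Grignard is too poor a nucleophile to compete with 11 for the aryne, and adding the activator last keeps the aryne concentration low. The ortho-bromo aryl-magnesium 14 never leaves −78 °C before it is brominated, which is the reason for choosing triflate over a slower sulfonate leaving group and which prevents a second elimination of MgBrCl.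

Step 10
Reactants: 15 bis(2,3-dibromo-4,5-dimethoxyphenyl)methane
Product: 16 bis(2,3-dibromo-4,5-dihydroxyphenyl)methane (CNP0260813.0)
Conditions: BBr3 (8 equiv), CH2Cl2, −78 °C → rt; then H2O, 0 °C, under argon
Reagents that add atoms: none
Why: Lewis-acid-mediated cleavage of aryl methyl ethers (bromide attacks the methyl group of the boron-complexed ether) is the standard unmasking of brominated catechols and leaves aryl bromides and the diarylmethane untouched.

**Compound list**
1 | 3-bromo-4,5-dimethoxybenzaldehyde | COc1cc(C=O)cc(Br)c1OC | starting material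
2 | 3-bromo-4,5-dimethoxyphenyl formate | COc1cc(OC=O)cc(Br)c1OC | intermediate
3 | 3-bromo-4,5-dimethoxyphenol | COc1cc(O)cc(Br)c1OC | intermediate
4 | 3-bromo-2-iodo-4,5-dimethoxyphenol | COc1cc(O)c(I)c(Br)c1OC | intermediate
5 | 3-bromo-2-iodo-4,5-dimethoxyphenyl trifluoromethanesulfonate | COc1cc(OS(=O)(=O)C(F)(F)F)c(I)c(Br)c1OC | intermediate
6 | 5-bromovanillin (3-bromo-4-hydroxy-5-methoxybenzaldehyde) | COc1cc(C=O)cc(Br)c1O | starting material
7 | 2,3-dibromo-4-hydroxy-5-methoxybenzaldehyde | COc1cc(C=O)c(Br)c(Br)c1O | intermediate
8 | 2,3-dibromo-4,5-dimethoxybenzaldehyde | COc1cc(C=O)c(Br)c(Br)c1OC | intermediate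
9 | (2,3-dibromo-4,5-dimethoxyphenyl)methanol | COc1cc(CO)c(Br)c(Br)c1OC | intermediate
10 | 2,3-dibromo-4,5-dimethoxybenzyl chloride | COc1cc(CCl)c(Br)c(Br)c1OC | intermediate
11 | (2,3-dibromo-4,5-dimethoxybenzyl)magnesium chloride | COc1cc(C[Mg]Cl)c(Br)c(Br)c1OC | intermediate
12 | 3-bromo-2-(chloromagnesio)-4,5-dimethoxyphenyl trifluoromethanesulfonate | COc1cc(OS(=O)(=O)C(F)(F)F)c([Mg]Cl)c(Br)c1OC | intermediate
13 | 3-bromo-4,5-dimethoxybenzyne (3-bromo-4,5-dimethoxy-1,2-didehydrobenzene) | COC1=CC#CC(Br)=C1OC | intermediate
14 | [2-bromo-6-(2,3-dibromo-4,5-dimethoxybenzyl)-3,4-dimethoxyphenyl]magnesium chloride | COc1cc(Cc2cc(OC)c(OC)c(Br)c2Br)c([Mg]Cl)c(Br)c1OC | intermediate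
15 | bis(2,3-dibromo-4,5-dimethoxyphenyl)methane | COc1cc(Cc2cc(OC)c(OC)c(Br)c2Br)c(Br)c(Br)c1OC | intermediate
16 | bis(2,3-dibromo-4,5-dihydroxyphenyl)methane | Oc1cc(Cc2cc(O)c(O)c(Br)c2Br)c(Br)c(Br)c1O | target

**Count**
Total steps: 10. Longest linear sequence: 7 (steps 4, 5, 6, 7, 8, 9, 10).

**Steps most likely to fail**

1. Step 9.
- What may go wrong: the aryne may be captured by the activator or by the newly formed aryl-magnesium, leading to oligomers. The benzylic Grignard may add through its ring ortho carbon or with eroded regioselectivity. Iodine may be transferred from unreacted 5 to 14. MgBrCl may be eliminated from 14 before bromination.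
- Fallback: it sets out from benzyl alcohol 9 and comes back to the route at target 16. Acid-catalysed Friedel–Crafts benzylation of commercial 2-bromo-6-methoxyphenol with 9 (TfOH cat., (CF3)2CHOH, rt), directed para to the free hydroxyl, should give 2-bromo-4-(2,3-dibromo-4,5-dimethoxybenzyl)-6-methoxyphenol F1. Electrophilic bromination (Br2, AcOH, rt) para to the methoxy group, the site also used in step 4, should give 2,3-dibromo-4-(2,3-dibromo-4,5-dimethoxybenzyl)-6-methoxyphenol F2. Its three methyl ethers are cleaved under the conditions of step 10 to give 16.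

2. Step 8.
- What may go wrong: Wurtz homocoupling of the benzylic chloride with the Grignard reagent already formed, and competing insertion of magnesium into the aryl C–Br bonds, would lower the titre and contaminate the reagent.
- Fallback: it sets out from benzyl chloride 10 and comes back at Grignard reagent 11. Zinc-mediated Barbier-type coupling of 10 with Bu3SnCl (Zn dust, THF/sat. aq NH4Cl, rt) should give tributyl(2,3-dibromo-4,5-dimethoxybenzyl)stannane F3. Tin–lithium exchange with MeLi (THF, −78 °C) should give (2,3-dibromo-4,5-dimethoxybenzyl)lithium F4. This is transmetalated in the same flask with MgCl2 to 11, so that no benzylic halide is ever exposed to the organometallic.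

3. Step 2.
- What may go wrong: iodination may also occur at C6 (the other position ortho to the hydroxyl), a second iodine may be introduced, or the para-methoxyphenol may be oxidised towards a quinone.
- Fallback: it sets out from aldehyde 1 and comes back at iodophenol 4. Iodination of the aldehyde (NIS, CF3CO2H, rt), where only the position para to the C5 methoxy group is activated and no second iodination is expected, should give 3-bromo-2-iodo-4,5-dimethoxybenzaldehyde F5. Baeyer–Villiger oxidation as in step 1 (mCPBA, CH2Cl2; then MeOH, HCl cat.) would pass through 3-bromo-2-iodo-4,5-dimethoxyphenyl formate F6 and deliver 4.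

**Further compounds**
F1 | step 9 | 2-bromo-4-(2,3-dibromo-4,5-dimethoxybenzyl)-6-methoxyphenol | COc1cc(Cc2cc(OC)c(OC)c(Br)c2Br)cc(Br)c1O
F2 | step 9 | 2,3-dibromo-4-(2,3-dibromo-4,5-dimethoxybenzyl)-6-methoxyphenol | COc1cc(Cc2cc(OC)c(OC)c(Br)c2Br)c(Br)c(Br)c1O
F3 | step 8 | tributyl(2,3-dibromo-4,5-dimethoxybenzyl)stannane | CCCC[Sn](CCCC)(CCCC)Cc1cc(OC)c(OC)c(Br)c1Br
F4 | step 8 | (2,3-dibromo-4,5-dimethoxybenzyl)lithium | [Li]Cc1cc(OC)c(OC)c(Br)c1Br
F5 | step 2 | 3-bromo-2-iodo-4,5-dimethoxybenzaldehyde | COc1cc(C=O)c(I)c(Br)c1OC
F6 | step 2 | 3-bromo-2-iodo-4,5-dimethoxyphenyl formate | COc1cc(OC=O)c(I)c(Br)c1OC
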